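## Analysis of the target

Target 16 is a 2-aryl-3-methyl-2,3-dihydrobenzofuran neolignan. Ring A is a benzene ring fused to a dihydrofuran ring made of O1, C2, C3, C3a and C7a; it carries a methoxy group at C7 and an (E)-prop-1-enyl group at C5. C2 carries ring B, a 3-hydroxy-4,5-dimethoxyphenyl group, and C3 carries a methyl group. The only stereocentres are the adjacent C2 and C3, both S, which places the ring B aryl group and the C3 methyl group trans on the five-membered ring, the thermodynamically preferred arrangement. The sensitive groups are the styrene-type propenyl group (acid, electrophiles, metal carbenoids), the single free phenol of ring B among two methyl ethers, and the C2–O1 benzylic aryl ether bond, which can ionise in strong acid and lose the C2 configuration. The difficulty is absolute control at C2 together with the trans relationship, on an electron-rich skeleton that has no directing handle near the stereocentres. The strategy rests on C2 being a benzylic ether methine: without the C2–C3 bond, C2 is the methylene of an aryl benzyl ether whose C–H bonds lie 1,5 to C3, a carbon bound to C3a of ring A. A carbenoid at C3 can therefore insert into one of the two enantiotopic C2–H bonds and close the dihydrofuran ring, provided C3 carries an ester that is later reduced to the methyl group.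

## Retrosynthetic reasoning

**16 to 14 and 15.** The C5–propenyl bond is cut first, giving aryl chloride 14 and propenyl borate 15. The alkene would be cyclopropanated by a metal carbenoid and is best kept away from acid, so it must arrive after ring formation and after deprotection. A chloride at C5 is inert to every step in between and is activated only by an electron-rich phosphine–palladium catalyst. The forward coupling has to keep the E geometry and tolerate the free phenol.

**14 to 13.** The ring B phenol is traced back to its methoxymethyl ether 13. The phenol would undergo O–H insertion with the carbenoid and would consume base and hydride later on. The acetal is stable to alkoxide and hydride and is removed by mild acid while no alkene is yet present.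

**13 to 12, 11 and 10.** The C3 methyl group is traced back, through sulfonate 12 and alcohol 11, to the ester of 10. No skeletal bond is cut. These three steps are the price of needing an acceptor group on the carbenoid carbon, and none of them touches C2 or C3.

**10 to 9.** The trans ester 10 comes from the cis ester 9 by inversion at C3, the only acidic stereocentre. The insertion delivers the cis isomer kinetically, and the trans isomer is the more stable one, so a catalytic amount of base should suffice.

**9 to 8.** The C2–C3 bond is cut, which opens the dihydrofuran ring and gives the diazo ester 8. This is the only cut that turns both stereocentres into prochiral centres while leaving two intact aromatic rings joined by a plain ether. Cutting O1–C2 would demand a stereocontrolled C–O bond formation at a benzylic carbon next to a stereocentre, and cutting C3–C3a would demand an arylation or an aryl shift. One catalytic step then gives the ring, the C–C bond and both stereocentres; the forward reaction has to choose one of two enantiotopic benzylic hydrogens.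

**8 to 6 and 7.** The bond between C3a and the diazo carbon is cut, giving aryl iodide 6 and diazo ester 7. Direct coupling at the C–H bond of 7 brings in the ester and the diazo group together, so no arylacetate synthesis and no diazo transfer are needed. Iodide is chosen so that palladium distinguishes it from the chloride at the future C5.

**6 to 5 and 3.** The O–CH2 bond (the future O1–C2) is cut, giving phenol 5 and benzylic alcohol 3. A dehydrative coupling joins them under neutral conditions and avoids a labile, electron-rich benzylic halide.

**5 to 4; 3 to 2 to 1.** The C–I bond of 5 is made by iodination of 4 at the only free position ortho to the phenol. Alcohol 3 comes from aldehyde 1 by protection of the phenol (giving 2) and reduction.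

## Alternatives that were turned down

**Alternative 1: sulfonium ylide (4+1) annulation onto an ortho-quinone methide.**
- Disconnection: O1–C2 and C2–C3 are both cut. C2 arrives as a ring B benzylidene unit on a chiral sulfonium salt. C3, with its methyl group, is the exocyclic carbon of the quinone methide released from sulfone A2.
- Forward key step: Cs2CO3 eliminates sulfinate from A2 and deprotonates the sulfonium salt. The ylide adds to the exocyclic carbon (C2–C3), and the phenoxide displaces the sulfide (O1–C2), giving A1.
- For: it is convergent and delivers the methyl group and the trans relationship directly. A1 is only a cross-coupling and a desilylation from the target. On step economy it is clearly stronger than the chosen route, which spends three steps turning an ester into a methyl group and one step on epimerisation.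
- Against: both stereocentres are set in an intermolecular addition of a semi-stabilised benzylic ylide to a planar, transient quinone methide. Facial control at C3 depends on the alkene geometry of that intermediate and on a betaine that may form reversibly. An ethylidene quinone methide can also tautomerise to the vinylphenol or oligomerise before it is trapped. A sulfonium salt on a trioxygenated benzyl group ionises easily. A stoichiometric chiral sulfide is needed.
- Comparison: the chosen route offers a catalytic, intramolecular stereo-determining step in which only C2 must be controlled, while C3 is put right by thermodynamics.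

**Alternative 2: oxidative ring contraction of an enantiopure flavanone.**
- Disconnection: the C3–C3a bond is cut. Ring A is attached through a carbonyl carbon in flavanone A3, where C2 is already set.
- Forward key step: PhI(OAc)2 and H2SO4 in HC(OMe)3 form the enol ether and place trivalent iodine on the future C3. The ring A carbon migrates to C3 as iodobenzene leaves, and the former carbonyl carbon ends up as the methyl ester of A4.
- For: the trans ester is obtained directly, so it is stronger than the chosen route in saving the epimerisation step. It also needs no diazo compound and no rhodium catalyst.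
- Against: A3 is configurationally fragile, because flavanones racemise through reversible ring opening to the hydroxychalcone, and the contraction is run in strong acid. With an electron-rich ring B, migration of ring B (leading to the isoflavone) and dehydrogenation to the flavone compete with the wanted shift of ring A. The oxidant can attack the two electron-rich arenes, and the silyl ether is at risk in acid. The sequence after A4 is the same as from 10, so nothing is gained in length.
- Comparison: the chosen route sets C2 in a step that cannot racemise it afterwards and uses neutral, non-oxidising conditions.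

**Alternative 3: ring A grown on a chiral lactone by pyrone cycloaddition.**
- Disconnection: C3a–C4 and C7a–C7 are cut, so ring A is built last. Both stereocentres sit in the trans lactone A6.
- Forward key step: the silyl ketene acetal of A6 is heated with bromopyrone ester A7. Cycloaddition with inverse electron demand, loss of CO2 and loss of silanol give arene A5.
- For: the stereocentres are fixed early in a small lactone by reliable chemistry and no longer depend on an asymmetric reaction on a new substrate. On stereochemical security it is stronger than the chosen route. The regiochemistry follows from the polarisation of the two partners.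
- Against: A5 carries bromine at C7 and an ester at C5, and neither is what the target needs. C7 requires a C–O coupling at a hindered position and C5 requires reduction and an E-selective ethylidenation, on top of the lactone synthesis and the deprotection. This makes the route the longest of the four.
- Comparison: the chosen route buys both rings with the correct oxygenation pattern and needs only one cross-coupling on ring A.

Key step: step 6

Assumption: the sense of induction is taken from the behaviour of this catalyst family with simpler aryl benzyl ethers, where the S-configured phthaloyl-tert-leucinate complex leads to the 2R cis ester. The mirror-image complex Rh2(R-PTTL)4, dirhodium tetrakis[N-phthaloyl-(R)-tert-leucinate], is therefore specified for the 2S series, and the assignment should be confirmed on the first batch of 9.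

## Route

Step 1
Reactants: 1 3-hydroxy-4,5-dimethoxybenzaldehyde
Product: 2 3,4-dimethoxy-5-(methoxymethoxy)benzaldehyde
Conditions: MOMCl, iPr2NEt, CH2Cl2, 0 °C → rt
Reagents that add atoms: chloromethyl methyl ether (MOMCl), COCCl
Why: O-alkylation of the phenol (acetal protection); the phenol is the only nucleophilic site and the aldehyde is inert to the amine base.

Step 2
Reactants: 2 3,4-dimethoxy-5-(methoxymethoxy)benzaldehyde
Product: 3 [3,4-dimethoxy-5-(methoxymethoxy)phenyl]methanol
Conditions: NaBH4, MeOH, 0 °C
Reagents that add atoms: none
Why: Borohydride reduction of an aromatic aldehyde; the acetal and the aryl ethers are not affected.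

Step 3
Reactants: 4 4-chloro-2-methoxyphenol
Product: 5 4-chloro-2-iodo-6-methoxyphenol
Conditions: I2, KI, NaHCO3, H2O/THF, 0 °C → rt
Reagents that add atoms: iodine, II
Why: Electrophilic aromatic iodination through the phenoxide; the para position is blocked by chlorine and one ortho position by the methoxy group, so the phenoxide directs iodine to the single free ortho carbon.

Step 4
Reactants: 5 4-chloro-2-iodo-6-methoxyphenol, 3 [3,4-dimethoxy-5-(methoxymethoxy)phenyl]methanol
Product: 6 5-chloro-2-{[3,4-dimethoxy-5-(methoxymethoxy)phenyl]methoxy}-1-iodo-3-methoxybenzene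
Conditions: PPh3, DIAD, THF, 0 °C → rt
Reagents that add atoms: none
Why: Mitsunobu etherification; the phenol, made more acidic by the ortho iodine and para chlorine, is a good pronucleophile for the activated primary benzylic alcohol, and the neutral conditions spare the acetal.

Step 5
Reactants: 6 5-chloro-2-{[3,4-dimethoxy-5-(methoxymethoxy)phenyl]methoxy}-1-iodo-3-methoxybenzene, 7 ethyl diazoacetate
Product: 8 ethyl 2-{5-chloro-2-[3,4-dimethoxy-5-(methoxymethoxy)benzyloxy]-3-methoxyphenyl}-2-diazoacetate
Conditions: Pd(PPh3)4 (5 mol %), Ag2CO3, Et3N, toluene, rt
Reagents that add atoms: none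
Why: Palladium-catalysed cross-coupling of an aryl iodide with the C–H bond of an acceptor diazo compound; zerovalent palladium inserts into the C–I bond (not the C–Cl bond) at room temperature, the diazo carbon is palladated with the help of base and silver, and reductive elimination is faster than loss of the diazo group.

Step 6
Reactants: 8 ethyl 2-{5-chloro-2-[3,4-dimethoxy-5-(methoxymethoxy)benzyloxy]-3-methoxyphenyl}-2-diazoacetate
Product: 9 ethyl (2S,3R)-5-chloro-2-[3,4-dimethoxy-5-(methoxymethoxy)phenyl]-7-methoxy-2,3-dihydro-1-benzofuran-3-carboxylate (cis)
Conditions: Rh2(R-PTTL)4 (1 mol %), toluene, −78 → −60 °C, slow addition of 8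
Reagents that add atoms: none
Why: The dirhodium tetracarboxylate (two divalent rhodium centres) attacks the diazo carbon of 8 and expels nitrogen to give a donor/acceptor carbenoid at the future C3, which engages one benzylic C–H bond of the ether methylene in a concerted, asynchronous three-centre transition state with hydride-transfer character, so that C2–C3 and C3–H form together and the catalyst is released. The closest known reaction type is the enantioselective intramolecular C–H insertion of aryldiazoacetates into the benzylic position of aryl benzyl ethers with phthaloyl-amino-acid dirhodium carboxylates, which gives cis-2-aryl-2,3-dihydrobenzofuran-3-carboxylates. The dihydrofuran ring closes in the 1,5-insertion mode (carbenoid carbon, C3a, C7a, O1, C2), the favoured five-membered mode; no other C–H bond can reach the carbenoid in this way, since the ring A methoxy group is meta to the carbenoid carbon and the acetal hydrogens are remote. C2 is set by the catalyst: the chiral pocket of the four N-phthaloyl-(R)-tert-leucinate ligands distinguishes the two enantiotopic benzylic hydrogens, and the R-configured complex is chosen to deliver 2S. C3 is set relative to C2 by the transition-state geometry, in which the ring B aryl group turns away from the ligand wall and ends up cis to the ester (3R); this centre is corrected in step 7. The step needs site selectivity, cis selectivity and enantioselectivity and must outrun carbenoid dimerisation: the ether oxygen and the electron-rich ring B stabilise the positive charge that builds up at C2, the donor/acceptor carbenoid is selective enough to react at low temperature, and slow addition keeps the diazo concentration low. The chloride, the methyl ethers and the acetal are inert to the carbenoid.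

Step 7
Reactants: 9 ethyl (2S,3R)-5-chloro-2-[3,4-dimethoxy-5-(methoxymethoxy)phenyl]-7-methoxy-2,3-dihydro-1-benzofuran-3-carboxylate
Product: 10 ethyl (2S,3S)-5-chloro-2-[3,4-dimethoxy-5-(methoxymethoxy)phenyl]-7-methoxy-2,3-dihydro-1-benzofuran-3-carboxylate (trans)
Conditions: NaOEt (0.2 equiv), EtOH, 0 °C → rt
Reagents that add atoms: none
Why: Thermodynamic epimerisation through the ester enolate; the trans isomer relieves the eclipsing of aryl and ester groups, ethoxide matches the ester, and C2 has no acidic hydrogen. Expulsion of O1 from the enolate is disfavoured because the C2–O1 bond lies close to the nodal plane of the exocyclic enolate.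

Step 8
Reactants: 10 ethyl (2S,3S)-5-chloro-2-[3,4-dimethoxy-5-(methoxymethoxy)phenyl]-7-methoxy-2,3-dihydro-1-benzofuran-3-carboxylate
Product: 11 [(2S,3R)-5-chloro-2-[3,4-dimethoxy-5-(methoxymethoxy)phenyl]-7-methoxy-2,3-dihydro-1-benzofuran-3-yl]methanol (trans)
Conditions: LiAlH4, THF, 0 °C
Reagents that add atoms: none
Why: Hydride reduction of the ester to the primary alcohol; the aryl chloride and the acetal are stable at 0 °C and no stereocentre is touched (the descriptor at C3 changes only through the priority rules).

Step 9
Reactants: 11 [(2S,3R)-5-chloro-2-[3,4-dimethoxy-5-(methoxymethoxy)phenyl]-7-methoxy-2,3-dihydro-1-benzofuran-3-yl]methanol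
Product: 12 [(2S,3R)-5-chloro-2-[3,4-dimethoxy-5-(methoxymethoxy)phenyl]-7-methoxy-2,3-dihydro-1-benzofuran-3-yl]methyl 4-methylbenzenesulfonate
Conditions: TsCl, Et3N, DMAP (cat.), CH2Cl2, 0 °C → rt
Reagents that add atoms: 4-methylbenzenesulfonyl chloride (TsCl), Cc1ccc(cc1)S(Cl)(=O)=O
Why: Sulfonylation of the only hydroxyl group in the molecule; it turns the primary alcohol into a leaving group.

Step 10
Reactants: 12 [(2S,3R)-5-chloro-2-[3,4-dimethoxy-5-(methoxymethoxy)phenyl]-7-methoxy-2,3-dihydro-1-benzofuran-3-yl]methyl 4-methylbenzenesulfonate
Product: 13 (2S,3S)-5-chloro-2-[3,4-dimethoxy-5-(methoxymethoxy)phenyl]-7-methoxy-3-methyl-2,3-dihydro-1-benzofuran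
Conditions: LiEt3BH, THF, 0 °C → rt
Reagents that add atoms: none
Why: SN2 displacement of a primary tosylate by a strongly nucleophilic borohydride; aryl chlorides and acetals are inert to it, and C3 is not involved.

Step 11
Reactants: 13 (2S,3S)-5-chloro-2-[3,4-dimethoxy-5-(methoxymethoxy)phenyl]-7-methoxy-3-methyl-2,3-dihydro-1-benzofuran
Product: 14 5-[(2S,3S)-5-chloro-7-methoxy-3-methyl-2,3-dihydro-1-benzofuran-2-yl]-2,3-dimethoxyphenol
Conditions: HCl (cat.), MeOH, 40 °C
Reagents that add atoms: none
Why: Acid-catalysed transacetalisation of the aryl methoxymethyl ether; the methyl ethers are stable, and the C2–O1 bond should hold because the para methoxy group of ring B is twisted by its two neighbours and the two meta oxygens disfavour a benzylic cation. The step is placed before the alkene is introduced so that no styrene meets acid.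

Step 12
Reactants: 14 5-[(2S,3S)-5-chloro-7-methoxy-3-methyl-2,3-dihydro-1-benzofuran-2-yl]-2,3-dimethoxyphenol, 15 potassium (E)-prop-1-enyltrifluoroborate
Product: 16 2,3-dimethoxy-5-[(2S,3S)-7-methoxy-3-methyl-5-[(E)-prop-1-enyl]-2,3-dihydro-1-benzofuran-2-yl]phenol
Conditions: Pd(OAc)2 (3 mol %), SPhos (6 mol %), K2CO3, 1,4-dioxane/H2O, 90 °C
Reagents that add atoms: none
Why: Suzuki–Miyaura coupling; the electron-rich dialkylbiarylphosphine enables oxidative addition into the electron-rich C–Cl bond, slow release of the boronic acid from the trifluoroborate limits protodeboronation, and transmetalation and reductive elimination retain the E geometry. The phenol is carried as its phenoxide with extra base.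

## Compound list

1 | 3-hydroxy-4,5-dimethoxybenzaldehyde | O=Cc1cc(O)c(OC)c(OC)c1 | starting material
2 | 3,4-dimethoxy-5-(methoxymethoxy)benzaldehyde | O=Cc1cc(OCOC)c(OC)c(OC)c1 | intermediate
3 | [3,4-dimethoxy-5-(methoxymethoxy)phenyl]methanol | OCc1cc(OCOC)c(OC)c(OC)c1 | intermediate
4 | 4-chloro-2-methoxyphenol | COc1cc(Cl)ccc1O | starting material
5 | 4-chloro-2-iodo-6-methoxyphenol | COc1cc(Cl)cc(I)c1O | intermediate
6 | 5-chloro-2-{[3,4-dimethoxy-5-(methoxymethoxy)phenyl]methoxy}-1-iodo-3-methoxybenzene | COc1cc(Cl)cc(I)c1OCc1cc(OCOC)c(OC)c(OC)c1 | intermediate
7 | ethyl diazoacetate | CCOC(=O)C=[N+]=[N-] | starting material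
8 | ethyl 2-{5-chloro-2-[3,4-dimethoxy-5-(methoxymethoxy)benzyloxy]-3-methoxyphenyl}-2-diazoacetate | CCOC(=O)C(=[N+]=[N-])c1cc(Cl)cc(OC)c1OCc1cc(OCOC)c(OC)c(OC)c1 | intermediate
9 | ethyl (2S,3R)-5-chloro-2-[3,4-dimethoxy-5-(methoxymethoxy)phenyl]-7-methoxy-2,3-dihydro-1-benzofuran-3-carboxylate (cis) | Clc1cc(OC)c2c(c1)[C@@H](C(=O)OCC)[C@@H](c1cc(OCOC)c(OC)c(OC)c1)O2 | intermediate
10 | ethyl (2S,3S)-5-chloro-2-[3,4-dimethoxy-5-(methoxymethoxy)phenyl]-7-methoxy-2,3-dihydro-1-benzofuran-3-carboxylate (trans) | Clc1cc(OC)c2c(c1)[C@H](C(=O)OCC)[C@@H](c1cc(OCOC)c(OC)c(OC)c1)O2 | intermediate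
11 | [(2S,3R)-5-chloro-2-[3,4-dimethoxy-5-(methoxymethoxy)phenyl]-7-methoxy-2,3-dihydro-1-benzofuran-3-yl]methanol (trans) | Clc1cc(OC)c2c(c1)[C@H](CO)[C@@H](c1cc(OCOC)c(OC)c(OC)c1)O2 | intermediate
12 | [(2S,3R)-5-chloro-2-[3,4-dimethoxy-5-(methoxymethoxy)phenyl]-7-methoxy-2,3-dihydro-1-benzofuran-3-yl]methyl 4-methylbenzenesulfonate | Clc1cc(OC)c2c(c1)[C@H](COS(=O)(=O)c1ccc(C)cc1)[C@@H](c1cc(OCOC)c(OC)c(OC)c1)O2 | intermediate
13 | (2S,3S)-5-chloro-2-[3,4-dimethoxy-5-(methoxymethoxy)phenyl]-7-methoxy-3-methyl-2,3-dihydro-1-benzofuran | Clc1cc(OC)c2c(c1)[C@H](C)[C@@H](c1cc(OCOC)c(OC)c(OC)c1)O2 | intermediate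
14 | 5-[(2S,3S)-5-chloro-7-methoxy-3-methyl-2,3-dihydro-1-benzofuran-2-yl]-2,3-dimethoxyphenol | Clc1cc(OC)c2c(c1)[C@H](C)[C@@H](c1cc(O)c(OC)c(OC)c1)O2 | intermediate
15 | potassium (E)-prop-1-enyltrifluoroborate | C/C=C/[B-](F)(F)F.[K+] | starting material
16 | 2,3-dimethoxy-5-[(2S,3S)-7-methoxy-3-methyl-5-[(E)-prop-1-enyl]-2,3-dihydro-1-benzofuran-2-yl]phenol | C/C=C/c1cc(OC)c2c(c1)[C@H](C)[C@@H](c1cc(O)c(OC)c(OC)c1)O2 | target

## Step count and least certain steps

Total: 12 steps. Longest linear sequence: 11 steps (1 to 16 through steps 1, 2 and 4 to 12); the branch from 4 adds step 3.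

**Step 6 (key step).** The discrimination between the two enantiotopic benzylic hydrogens may be poorer than with simpler ethers. The methoxy group next to the benzyloxy oxygen forces the O–CH2 bond out of the ring A plane and changes how the substrate sits in the catalyst pocket. The very electron-rich ring B may also favour a stepwise hydride-transfer pathway that erodes stereocontrol, and carbenoid dimerisation may compete. A crystalline intermediate such as 10 or 11 offers a chance to raise the enantiomeric purity. Fallback: setting out from 8, the insertion is run with achiral Rh2(OAc)4 in CH2Cl2 to give the racemic cis ester F1. NaOEt in EtOH should convert it into the racemic trans ester F2, and LiAlH4 should reduce this to the racemic trans alcohol F3. Preparative chromatography on a chiral stationary phase then separates the enantiomers, and the 2S,3R enantiomer is 11, where the route is rejoined.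

**Step 5.** Coupling at an iodide flanked by the bulky benzyloxy group may be slow. Palladium-induced decomposition of 7 or of the product diazo ester (carbene formation and dimerisation) could then take over, and traces of phosphine could be carried into step 6. Fallback: setting out from 6, a Negishi-type coupling with the Reformatsky reagent BrZnCH2CO2Et (Pd(dba)2, XPhos, THF) should give ethyl 2-{5-chloro-2-[3,4-dimethoxy-5-(methoxymethoxy)benzyloxy]-3-methoxyphenyl}acetate F4. Regitz diazo transfer with 4-acetamidobenzenesulfonyl azide and DBU in MeCN then returns to 8.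

**Step 7.** The ester enolate may expel the O1 phenoxide and reclose, which would erode the configuration at C2, or equilibration may stop short of completion. Fallback: setting out from 9, LiAlH4 reduction should give the cis alcohol F5 and Dess–Martin periodinane the cis aldehyde F6. This far more acidic aldehyde should equilibrate with catalytic DBU in CH2Cl2 to the trans aldehyde F7 without any alkoxide. NaBH4 reduction then returns to 11.

**Step 12.** Oxidative addition into the electron-rich C–Cl bond may be sluggish, perhaps slowed further by the phenoxide, leaving time for protodeboronation of the propenyl boron species. Fallback: the polarity of the coupling is reversed. Setting out from 14, Miyaura borylation (bis(pinacolato)diboron, Pd2(dba)3, XPhos, KOAc, 1,4-dioxane) should give the aryl pinacolboronate F8. Suzuki–Miyaura coupling of F8 with (E)-1-bromoprop-1-ene (Pd(PPh3)4, K2CO3, 1,4-dioxane/H2O) then gives 16 directly; the alkenyl bromide adds to palladium easily and the arylboronate is robust.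

## Further compounds

F1 | step 6 | racemic ethyl cis-5-chloro-2-[3,4-dimethoxy-5-(methoxymethoxy)phenyl]-7-methoxy-2,3-dihydro-1-benzofuran-3-carboxylate (2S,3R and 2R,3S) | Clc1cc(OC)c2c(c1)[C@@H](C(=O)OCC)[C@@H](c1cc(OCOC)c(OC)c(OC)c1)O2.Clc1cc(OC)c2c(c1)[C@H](C(=O)OCC)[C@H](c1cc(OCOC)c(OC)c(OC)c1)O2
F2 | step 6 | racemic ethyl trans-5-chloro-2-[3,4-dimethoxy-5-(methoxymethoxy)phenyl]-7-methoxy-2,3-dihydro-1-benzofuran-3-carboxylate (2S,3S and 2R,3R) | Clc1cc(OC)c2c(c1)[C@H](C(=O)OCC)[C@@H](c1cc(OCOC)c(OC)c(OC)c1)O2.Clc1cc(OC)c2c(c1)[C@@H](C(=O)OCC)[C@H](c1cc(OCOC)c(OC)c(OC)c1)O2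
F3 | step 6 | racemic trans-[5-chloro-2-[3,4-dimethoxy-5-(methoxymethoxy)phenyl]-7-methoxy-2,3-dihydro-1-benzofuran-3-yl]methanol (2S,3R and 2R,3S) | Clc1cc(OC)c2c(c1)[C@H](CO)[C@@H](c1cc(OCOC)c(OC)c(OC)c1)O2.Clc1cc(OC)c2c(c1)[C@@H](CO)[C@H](c1cc(OCOC)c(OC)c(OC)c1)O2
F4 | step 5 | ethyl 2-{5-chloro-2-[3,4-dimethoxy-5-(methoxymethoxy)benzyloxy]-3-methoxyphenyl}acetate | CCOC(=O)Cc1cc(Cl)cc(OC)c1OCc1cc(OCOC)c(OC)c(OC)c1
F5 | step 7 | [(2S,3S)-5-chloro-2-[3,4-dimethoxy-5-(methoxymethoxy)phenyl]-7-methoxy-2,3-dihydro-1-benzofuran-3-yl]methanol (cis) | Clc1cc(OC)c2c(c1)[C@@H](CO)[C@@H](c1cc(OCOC)c(OC)c(OC)c1)O2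
F6 | step 7 | (2S,3R)-5-chloro-2-[3,4-dimethoxy-5-(methoxymethoxy)phenyl]-7-methoxy-2,3-dihydro-1-benzofuran-3-carbaldehyde (cis) | Clc1cc(OC)c2c(c1)[C@@H](C=O)[C@@H](c1cc(OCOC)c(OC)c(OC)c1)O2
F7 | step 7 | (2S,3S)-5-chloro-2-[3,4-dimethoxy-5-(methoxymethoxy)phenyl]-7-methoxy-2,3-dihydro-1-benzofuran-3-carbaldehyde (trans) | Clc1cc(OC)c2c(c1)[C@H](C=O)[C@@H](c1cc(OCOC)c(OC)c(OC)c1)O2
F8 | step 12 | 2,3-dimethoxy-5-[(2S,3S)-7-methoxy-3-methyl-5-(4,4,5,5-tetramethyl-1,3,2-dioxaborolan-2-yl)-2,3-dihydro-1-benzofuran-2-yl]phenol | CC1(C)OB(OC1(C)C)c1cc(OC)c2c(c1)[C@H](C)[C@@H](c1cc(O)c(OC)c(OC)c1)O2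
A1 | alternative 1 | (2S,3S)-5-bromo-2-[3,4-dimethoxy-5-(triisopropylsilyloxy)phenyl]-7-methoxy-3-methyl-2,3-dihydro-1-benzofuran | Brc1cc(OC)c2c(c1)[C@H](C)[C@@H](c1cc(O[Si](C(C)C)(C(C)C)C(C)C)c(OC)c(OC)c1)O2
A2 | alternative 1 | 4-bromo-2-methoxy-6-[1-(4-methylbenzenesulfonyl)ethyl]phenol (racemic) | CC(c1cc(Br)cc(OC)c1O)S(=O)(=O)c1ccc(C)cc1
A3 | alternative 2 | (2S)-6-bromo-2-[3,4-dimethoxy-5-(triisopropylsilyloxy)phenyl]-8-methoxy-2,3-dihydro-4H-chromen-4-one | O=C1C[C@@H](c2cc(O[Si](C(C)C)(C(C)C)C(C)C)c(OC)c(OC)c2)Oc2c(OC)cc(Br)cc12
A4 | alternative 2 | methyl (2S,3S)-5-bromo-2-[3,4-dimethoxy-5-(triisopropylsilyloxy)phenyl]-7-methoxy-2,3-dihydro-1-benzofuran-3-carboxylate (trans) | Brc1cc(OC)c2c(c1)[C@H](C(=O)OC)[C@@H](c1cc(O[Si](C(C)C)(C(C)C)C(C)C)c(OC)c(OC)c1)O2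
A5 | alternative 3 | methyl (2S,3S)-7-bromo-2-[3,4-dimethoxy-5-(methoxymethoxy)phenyl]-3-methyl-2,3-dihydro-1-benzofuran-5-carboxylate | COC(=O)c1cc(Br)c2c(c1)[C@H](C)[C@@H](c1cc(OCOC)c(OC)c(OC)c1)O2
A6 | alternative 3 | (4S,5S)-5-[3,4-dimethoxy-5-(methoxymethoxy)phenyl]-4-methyloxolan-2-one (trans) | O=C1C[C@H](C)[C@@H](c2cc(OCOC)c(OC)c(OC)c2)O1
A7 | alternative 3 | methyl 3-bromo-2-oxo-2H-pyran-5-carboxylate | COC(=O)C1=COC(=O)C(Br)=C1
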